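**The time.** At 80 min I must say where the charged substrate stands in this flask, so I begin with how much substrate that time leaves.

- south-west: substrate 2.5 M; partner 1 equiv; run made earlier
- flask: substrate 2.5 M; partner 0.700 equiv; time 80 min

south-west run (percent of the substrate charged)

| time / min | isomer of the product / % | intermediate / % | substrate / % | homo product / % | target / % |
|---|---|---|---|---|---|
| 2.00 | 0.5 | 3.6 | 96.7 | 0.4 | 0 |
| 3.00 | 0 | 4.8 | 95.3 | 0 | 0 |
| 5.00 | 0 | 7.1 | 92.0 | 0 | 0.6 |
| 8.00 | 0.1 | 10.0 | 88.4 | 0.2 | 0 |
| 15.0 | 1.1 | 16.7 | 79.6 | 1.3 | 2.7 |
| 25.0 | 1.3 | 21.3 | 69.4 | 2.7 | 6.2 |

(scatter of a reading: 0.5 percentage points)

1. where most of what was charged as substrate, at 80 min is found (intermediate / homo product / target / substrate / isomer of the product)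
2. the largest share itself, whichever of these holds it, in percent of the substrate charged

- in percentages every species weighs as the substrate in it: one homo product counts as two

**Loss constant.** My first link is the loss constant, the fraction of the remaining substrate that goes each minute (a first-order rate constant). The south-west reading at 25.0 min gives 0.0146 /min, and the one at 8.00 min gives 0.0154 /min. Partner is not among the readings, so taking this loss to need no partner is my assumption. By this reckoning this flask keeps 31.1% of its substrate.

**The drain.** Can intermediate exceed that? Between 15.0 min and 25.0 min substrate falls 10 percentage points while intermediate rises 4.6 points. The difference, divided by the mean intermediate and the interval, reads as a drain constant of 0.0295 /min. Two constants in series, held to 80 min, reckon 21.2% as intermediate in this flask.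

**Weak link.** That drain was read at 1 equiv of partner, and this flask has 0.700 equiv. Scaling the whole drain with the charge gives 0.0206 /min and lifts my reckoned intermediate to 28.8%, narrowly less than reckoned substrate. The other 40.1% I share among target, homo product and isomer of the product as they stand in the south-west reading at 25.0 min, which gives target 24.4%, less than reckoned substrate. I commit to substrate at 31.1%.

**The forecast.** The forecast also names substrate, but at 57%, which differs from my share. Its ground: “Substrate loss in the south-west run follows simple second-order behaviour”.

**The flask.** This flask gives substrate at 30.1%, with intermediate at 25.2%.

    substrate → intermediate (k = 0.0150 /min)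
    partner + intermediate → target (k = 0.00940 /M/min)
    2 intermediate → homo product (k = 0.00930 /M/min)
    target ⇌ isomer of the product (K = 1.10, k = 0.0140 /min)

Moving partner to this flask's charge leaves south-west substrate at 68.7% at its last reading, as against 68.7% unchanged. The loss constant, carried to the neighbouring flask left until 2.5 h, reckons 11.2% of substrate. That flask holds 10.5%, and its largest share is homo product at 35.1%.

The earlier runs and the new flask were generated by integration with made-up constants; the scatter is artificial.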